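**Plan**
Numbering: C1 is the quaternary ring carbon (geranyl, prenyl). The ring then runs C2 (C=O), C3 (C-prenyl), C4 (C–OH), C5 (carbon bearing the benzoyl enol) and C6 (C=O).
Enabling feature: C3, C4, C5, C6, the benzoyl carbon and the phenyl ring form the skeleton of a 5-alkyl-3-phenylisoxazole-4-carbonyl unit. Its N–O bond stands in for the C4 oxygen and the benzoyl oxygen, and the hetero ring makes the C3 hydrogens acidic.
Retrosynthetic cuts, in order: benzoyl C–O to C–N (enaminone), N joined to the C4 oxygen (isoxazole), ring bond C2–C3, C1–geranyl, C1–prenyl, C1–C6, C3–prenyl.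
Forward: the isoxazole ring is bought, its 5-methyl group is prenylated, the acid is homologated to a β-keto ester, and C1 is alkylated twice. The carbocycle is the only ring made; it closes onto the isoxazole in step 5, and the hetero ring is then opened and hydrolysed.
Stereochemistry: C1 is the only stereocentre. It is set in step 4 by catalyst-controlled phase-transfer geranylation of a prochiral enolate and, being quaternary, cannot epimerise later. The E alkene comes with geranyl bromide.

Key step: step 5

Remark on tautomers and descriptors: the bicyclic enol, the enaminone and the target are mobile tautomers, each drawn as one form. C1 is S while C2 is an ester carbon and R once C2 is a ketone or enol carbon; this is a change of CIP rank only.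
Assumption: the (S,S)-ammonium salt is taken to give the S ester in step 4. If a first run shows the opposite sense, the equally available (R,R)-salt is used and nothing else changes.

Step 1
Reactants: 1 5-methyl-3-phenylisoxazole-4-carboxylic acid; 2 prenyl bromide (1-bromo-3-methylbut-2-ene)
Product: 4 5-(4-methylpent-3-en-1-yl)-3-phenylisoxazole-4-carboxylic acid, via dilithio dianion 3 (not isolated)
Conditions: n-BuLi (2.1 equiv), THF, −78 °C; then 2 (1.05 equiv), −78 → −20 °C; cold 1 M HCl work-up
Reagents that add atoms: prenyl bromide 2, CC(C)=CCBr; n-butyllithium, [Li]CCCC (supplies only the lithium of 3)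
Why: Lateral metalation of a 5-methylisoxazole as its carboxylate dianion: the first equivalent of base forms the carboxylate, the second removes a proton from the 5-methyl group (the most acidic C–H, held near the lithium carboxylate), and the carbanion of 3 displaces bromide at the primary end of 2 by SN2, which puts the prenyl group on C3.

Step 2
Reactants: 4 5-(4-methylpent-3-en-1-yl)-3-phenylisoxazole-4-carboxylic acid; 5 potassium methyl malonate
Product: 7 methyl 3-[5-(4-methylpent-3-en-1-yl)-3-phenylisoxazol-4-yl]-3-oxopropanoate, via acyl imidazolide 6 (not isolated)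
Conditions: 1,1'-carbonyldiimidazole (1.2 equiv), THF, 23 °C; then added to 5 (2 equiv), MgCl2 (2 equiv), Et3N (3 equiv), MeCN, 23 → 40 °C; cold 1 M HCl work-up
Reagents that add atoms: potassium methyl malonate 5, COC(=O)CC(=O)[O-].[K+]; 1,1'-carbonyldiimidazole, O=C(n1ccnc1)n1ccnc1 (supplies only the imidazolyl group of 6)
Why: Masamune–Brooks-type homologation: the acid is activated as imidazolide 6, and the magnesium-chelated enolate of the malonate half-ester is C-acylated with concomitant loss of CO2, forming the C1–C6 bond under near-neutral conditions that leave the alkene and the isoxazole alone.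

Step 3
Reactants: 7 methyl 3-[5-(4-methylpent-3-en-1-yl)-3-phenylisoxazol-4-yl]-3-oxopropanoate; 2 prenyl bromide
Product: 8 methyl (±)-5-methyl-2-{[5-(4-methylpent-3-en-1-yl)-3-phenylisoxazol-4-yl]carbonyl}hex-4-enoate
Conditions: K2CO3 (1.5 equiv), 2 (1.0 equiv), acetone, 23 → 45 °C
Reagents that add atoms: prenyl bromide 2, CC(C)=CCBr
Why: Classical β-keto ester alkylation: K2CO3 reversibly forms the stabilised enolate (far more acidic than the side-chain CH2), one equivalent of the allylic bromide C-alkylates it by SN2, and the labile α-centre is left racemic because step 4 flattens it again.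

Step 4
Reactants: 8 methyl (±)-5-methyl-2-{[5-(4-methylpent-3-en-1-yl)-3-phenylisoxazol-4-yl]carbonyl}hex-4-enoate; 9 geranyl bromide ((2E)-1-bromo-3,7-dimethylocta-2,6-diene)
Product: 10 methyl (2S,4E)-5,9-dimethyl-2-(3-methylbut-2-en-1-yl)-2-{[5-(4-methylpent-3-en-1-yl)-3-phenylisoxazol-4-yl]carbonyl}deca-4,8-dienoate
Conditions: 9 (1.2 equiv), (11bS,11'bS)-2,6-bis(3,4,5-trifluorophenyl)-3,3',5,5'-tetrahydro-4,4'-spirobi[dinaphtho[2,1-c:1',2'-e]azepin]-4-ium bromide (C56H34BrF6N, 3 mol %), Cs2CO3 (solid, 2 equiv), toluene, −20 → 0 °C
Reagents that add atoms: geranyl bromide 9, CC(C)=CCC/C(C)=C/CBr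
Why: Asymmetric phase-transfer alkylation of an α-substituted β-keto ester: the carbonate forms the fully substituted enolate at the solid surface, the axially chiral ammonium cation pairs with it and covers one face (the faces differ clearly because the enolate carbon carries CO2Me, prenyl and the bulky isoxazolyl enolate unit), and SN2 attack on the primary allylic bromide from the open face sets C1 as S under catalyst control, with the E alkene untouched.

Step 5
Reactants: 10 methyl (2S,4E)-5,9-dimethyl-2-(3-methylbut-2-en-1-yl)-2-{[5-(4-methylpent-3-en-1-yl)-3-phenylisoxazol-4-yl]carbonyl}deca-4,8-dienoate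
Product: 13 (5R)-5-[(2E)-3,7-dimethylocta-2,6-dien-1-yl]-6-hydroxy-5,7-bis(3-methylbut-2-en-1-yl)-3-phenyl-1,2-benzoxazol-4(5H)-one, via extended lithium enolate 11 (not isolated), via lithium enolate salt 12 (not isolated)
Conditions: LiN(SiMe3)2 (3.0 equiv), THF, argon, −78 → 0 °C; cold 0.5 M HCl work-up
Reagents that add atoms: LiN(SiMe3)2, [Li+].C[Si](C)(C)[N-][Si](C)(C)C (supplies only the lithium of 11 and 12; nothing from it remains in 13)
Why: The amide base removes one of the C3 hydrogens on the isoxazole 5-side chain, which the C6 ketone acidifies vinylogously through the ring C=C bond, and this gives extended enolate 11. The C3 terminus of 11 attacks the C2 methyl ester on the neighbouring quaternary carbon by addition–elimination with loss of methoxide, forming C2–C3 and the six-membered carbocycle fused to the isoxazole. The closest known reaction type is the Claisen acylation of laterally metalated 5-alkylisoxazoles by esters, run here intramolecularly as a vinylogous Dieckmann condensation; the closure is 6-(enolendo)-exo-trig, whereas attack through the α-carbon would require a four-membered ring. A second equivalent of base converts the acidic product at once into salt 12, which makes the closure irreversible and shields both acyl bonds at C1 from retro-Claisen attack by methoxide. No stereocentre is created, since C3 ends as an sp2 enol carbon, and C1 has no proton and breaks no bond, so its arrangement is carried over unchanged. The step needs deprotonation at C3 only and attack on the ester carbonyl only; this is secured because C1 is quaternary (the C3 hydrogens are the sole acidic ones), the 3-phenyl group removes the C3–H needed for base-induced isoxazole opening, and the base is non-nucleophilic and in excess.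

Step 6
Reactants: 13 (5R)-5-[(2E)-3,7-dimethylocta-2,6-dien-1-yl]-6-hydroxy-5,7-bis(3-methylbut-2-en-1-yl)-3-phenyl-1,2-benzoxazol-4(5H)-one
Product: 14 (6R)-2-[amino(phenyl)methylidene]-6-[(2E)-3,7-dimethylocta-2,6-dien-1-yl]-5-hydroxy-4,6-bis(3-methylbut-2-en-1-yl)cyclohex-4-ene-1,3-dione (NH2 on the side of the former isoxazole oxygen)
Conditions: Mo(CO)6 (1.0 equiv), MeCN/H2O (15:1), argon, reflux
Reagents that add atoms: none
Why: Reductive N–O cleavage of an isoxazole to a β-amino enone by Mo(CO)6 and water: the ring nitrogen binds zerovalent molybdenum, the weak N–O bond is reduced and water supplies the two hydrogens, and the four trisubstituted alkenes that hydrogenolysis would saturate are left intact.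

Step 7
Reactants: 14 (6R)-2-[amino(phenyl)methylidene]-6-[(2E)-3,7-dimethylocta-2,6-dien-1-yl]-5-hydroxy-4,6-bis(3-methylbut-2-en-1-yl)cyclohex-4-ene-1,3-dione
Product: 15 kolanone, (2R)-2-[(2E)-3,7-dimethylocta-2,6-dien-1-yl]-5-hydroxy-6-[hydroxy(phenyl)methylidene]-2,4-bis(3-methylbut-2-en-1-yl)cyclohex-4-ene-1,3-dione
Conditions: NaOH (2 M aq, 10 equiv), EtOH, degassed, argon, 70 °C; then cold 1 M HCl to pH 3
Reagents that add atoms: water, O
Why: Alkaline hydrolysis of a 2-(aminomethylidene)-1,3-dione, the known last stage of the isoxazole route to β-triketones: hydroxide adds to the benzylic enamine carbon and ammonia is expelled, deprotonation of the strongly acidic product drives the exchange and keeps the C1 acyl bonds safe from cleavage, and base is chosen over acid so that no alkene is protonated and no enol oxygen cyclises onto a prenyl group.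

**Compound list**
1 | 5-methyl-3-phenylisoxazole-4-carboxylic acid | Cc1onc(-c2ccccc2)c1C(=O)O | starting material
2 | prenyl bromide | CC(C)=CCBr | starting material
3 | dilithium salt of 1 (carboxylate and 5-CH2 carbanion) | [Li+].[Li+].[CH2-]c1onc(-c2ccccc2)c1C(=O)[O-] | intermediate (not isolated)
4 | 5-(4-methylpent-3-en-1-yl)-3-phenylisoxazole-4-carboxylic acid | CC(C)=CCCc1onc(-c2ccccc2)c1C(=O)O | intermediate
5 | potassium methyl malonate | COC(=O)CC(=O)[O-].[K+] | starting material
6 | 1-{[5-(4-methylpent-3-en-1-yl)-3-phenylisoxazol-4-yl]carbonyl}imidazole | CC(C)=CCCc1onc(-c2ccccc2)c1C(=O)n3ccnc3 | intermediate (not isolated)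
7 | methyl 3-[5-(4-methylpent-3-en-1-yl)-3-phenylisoxazol-4-yl]-3-oxopropanoate | COC(=O)CC(=O)c1c(CCC=C(C)C)onc1-c2ccccc2 | intermediate
8 | methyl (±)-5-methyl-2-{[5-(4-methylpent-3-en-1-yl)-3-phenylisoxazol-4-yl]carbonyl}hex-4-enoate | COC(=O)C(CC=C(C)C)C(=O)c1c(CCC=C(C)C)onc1-c2ccccc2 | intermediate
9 | geranyl bromide | CC(C)=CCC/C(C)=C/CBr | starting material
10 | methyl (2S,4E)-5,9-dimethyl-2-(3-methylbut-2-en-1-yl)-2-{[5-(4-methylpent-3-en-1-yl)-3-phenylisoxazol-4-yl]carbonyl}deca-4,8-dienoate | CC(C)=CCC/C(C)=C/C[C@](CC=C(C)C)(C(=O)OC)C(=O)c1c(CCC=C(C)C)onc1-c2ccccc2 | intermediate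
11 | extended lithium enolate of 10 (S; O-lithio at C6, exocyclic C3=C4 double bond) | CC(C)=CCC/C(C)=C/C[C@](CC=C(C)C)(C(=O)OC)C([O-])=C1C(=CCC=C(C)C)ON=C1c2ccccc2.[Li+] | intermediate (not isolated)
12 | lithium C2 enolate of 13 (R) | CC(C)=CCC/C(C)=C/C[C@]1(CC=C(C)C)C([O-])=C(CC=C(C)C)c2onc(-c3ccccc3)c2C1=O.[Li+] | intermediate (not isolated)
13 | (5R)-5-[(2E)-3,7-dimethylocta-2,6-dien-1-yl]-6-hydroxy-5,7-bis(3-methylbut-2-en-1-yl)-3-phenyl-1,2-benzoxazol-4(5H)-one | CC(C)=CCC/C(C)=C/C[C@]1(CC=C(C)C)C(O)=C(CC=C(C)C)c2onc(-c3ccccc3)c2C1=O | intermediate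
14 | (6R)-2-[amino(phenyl)methylidene]-6-[(2E)-3,7-dimethylocta-2,6-dien-1-yl]-5-hydroxy-4,6-bis(3-methylbut-2-en-1-yl)cyclohex-4-ene-1,3-dione | CC(C)=CCC/C(C)=C/C[C@]1(CC=C(C)C)C(O)=C(CC=C(C)C)C(=O)/C(=C(\N)c2ccccc2)C1=O | intermediate
15 | kolanone (R at C1) | CC(C)=CCC/C(C)=C/C[C@]1(CC=C(C)C)C(=O)C(CC=C(C)C)=C(O)/C(=C(\O)c2ccccc2)C1=O | target

**Count and risks**
Total steps: 7. Longest linear sequence: 7 (from 1 to 15).

Step 5. Attack on the neopentyl-type ester may be slow. Liberated methoxide could then add to C6 and fragment the chain by retro-Claisen cleavage before the ring closes. The fallback runs from 10 to 13 and lowers the oxidation level at C2 while keeping the same bond and ring. i-Bu2AlH (excess, CH2Cl2, −78 → 0 °C) reduces ester and ketone to the diol F1. A buffered Dess–Martin oxidation of both carbinols gives the non-enolisable keto aldehyde F2. Lithium 2,2,6,6-tetramethylpiperidide (THF, −78 °C) forms the same lateral anion, which adds to the aldehyde in a vinylogous aldol closure with no alkoxide released, giving the bicyclic β-hydroxy ketone F3. A second Dess–Martin oxidation returns to 13.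

Step 4. The acyclic enolate may form as a mixture of geometries, and a methyl ester offers the catalyst less bulk than the tert-butyl esters usually employed, so facial selectivity could be poor. The fallback runs from 8 to 10 and replaces asymmetric catalysis by resolution. Geranylation with 9 and K2CO3 in acetone, without a chiral salt, gives the racemic ester F4. Preparative supercritical-fluid chromatography on an amylose tris(3,5-dimethylphenylcarbamate) phase separates 10 from its (R)-enantiomer F5. The configuration is assigned by carrying a sample through to 15 and comparing chiroptical data with the natural product.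

Step 7. The doubly conjugated vinylogous amide may hydrolyse sluggishly. During long heating, C–C scission at the carbinolamine stage (loss of the benzoyl carbon as an amide) could compete with C–N scission. The fallback runs from 14 to 15 and activates the nitrogen before hydrolysis. Di-tert-butyl dicarbonate (3 equiv) with 4-(dimethylamino)pyridine in MeCN gives the N,O-bis(tert-butoxycarbonyl) derivative F6, in which nitrogen donation is switched off. LiOH in aqueous THF (0 → 23 °C) then adds to the benzylic carbon, expels tert-butyl carbamate and removes the enol carbonate. Cold acidification gives 15.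

**Further compounds**
F1 | step 5 | (2R)-2-[(2E)-3,7-dimethylocta-2,6-dien-1-yl]-2-(3-methylbut-2-en-1-yl)-1-[5-(4-methylpent-3-en-1-yl)-3-phenylisoxazol-4-yl]propane-1,3-diol (carbinol epimers) | CC(C)=CCC/C(C)=C/C[C@](CC=C(C)C)(CO)C(O)c1c(CCC=C(C)C)onc1-c2ccccc2
F2 | step 5 | (2R)-2-[(2E)-3,7-dimethylocta-2,6-dien-1-yl]-2-(3-methylbut-2-en-1-yl)-3-[5-(4-methylpent-3-en-1-yl)-3-phenylisoxazol-4-yl]-3-oxopropanal | CC(C)=CCC/C(C)=C/C[C@](CC=C(C)C)(C=O)C(=O)c1c(CCC=C(C)C)onc1-c2ccccc2
F3 | step 5 | (5R)-5-[(2E)-3,7-dimethylocta-2,6-dien-1-yl]-6-hydroxy-5,7-bis(3-methylbut-2-en-1-yl)-3-phenyl-6,7-dihydro-1,2-benzoxazol-4(5H)-one (epimers at C6 and C7) | CC(C)=CCC/C(C)=C/C[C@]1(CC=C(C)C)C(O)C(CC=C(C)C)c2onc(-c3ccccc3)c2C1=O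
F4 | step 4 | racemic methyl (4E)-5,9-dimethyl-2-(3-methylbut-2-en-1-yl)-2-{[5-(4-methylpent-3-en-1-yl)-3-phenylisoxazol-4-yl]carbonyl}deca-4,8-dienoate | CC(C)=CCC/C(C)=C/CC(CC=C(C)C)(C(=O)OC)C(=O)c1c(CCC=C(C)C)onc1-c2ccccc2
F5 | step 4 | (2R)-enantiomer of 10 | CC(C)=CCC/C(C)=C/C[C@@](CC=C(C)C)(C(=O)OC)C(=O)c1c(CCC=C(C)C)onc1-c2ccccc2
F6 | step 7 | N,O-bis(tert-butoxycarbonyl) derivative of 14 (carbamate on the enamine nitrogen, carbonate on the C2 enol oxygen, R at C1) | CC(C)=CCC/C(C)=C/C[C@]1(CC=C(C)C)C(OC(=O)OC(C)(C)C)=C(CC=C(C)C)C(=O)/C(=C(\NC(=O)OC(C)(C)C)c2ccccc2)C1=O
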